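The south-east run, charged with 1.39 of incoming ligand per starting complex, saw starting complex fall to 2.4% by 15.0 d. The north-east flask holds less ligand per complex, and its starting complex moved 0.4 percentage points between the last readings, against a scatter of 0.5 points. Incoming ligand is the limiting reagent here, so the ledger follows it, in per cent of the starting complex charged, at the last reading (5.00 d).

the same everywhere: incoming ligand 0.237 M
- north-east: starting complex 0.25 M; temperature 50 °C; the very flask that is asked about, followed so far
- south-east: starting complex 0.17 M; temperature 35 °C; run made earlier
- flask: starting complex 0.25 M; temperature 50 °C; time 8.0 d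

| run | time / d | complex with one exchanged / % | starting complex / % |
|---|---|---|---|
| north-east | 1.04 | 36.4 | 25.0 |
| north-east | 2.08 | 35.6 | 18.3 |
| north-east | 3.00 | 35.2 | 17.7 |
| north-east | 4.00 | 34.6 | 15.9 |
| north-east | 5.00 | 35.6 | 15.5 |
| south-east | 1.25 | 45.8 | 41.3 |
| south-east | 2.50 | 46.7 | 23.3 |
| south-east | 5.00 | 38.5 | 10.7 |
| south-east | 8.00 | 32.7 | 6.0 |
| south-east | 15.0 | 28.7 | 2.4 |

(each reading ± 0.5 percentage points)

- grey: change nothing and wait 8.0 d more
- amber: at 8.0 d take out 90% of the complex with one exchanged then present, then wait 8.0 d
- violet: at 8.0 d add incoming ligand, 50.0% of the amount charged, then wait 8.0 d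
- blue: at 8.0 d raise the temperature by 10 K, then wait 8.0 d

- removed complex with one exchanged is counted in
- the earlier runs were read with a standard deviation of 0.5 percentage points
- additions bring no volume worth counting

- complex with one exchanged, in percent of the starting complex first charged, at 8.0 d
- what to do for the largest gain in complex with one exchanged; "none" if nothing gains more than 2 percentage points (grey / amber / violet / blue / none)
- complex with one exchanged present, with what was taken out counted in, in percent of the starting complex first charged, after amber
- complex with one exchanged present, with what was taken out counted in, in percent of the starting complex first charged, after violet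

Ligand charged: 94.8%

Booked to first exchange: 84.5%

Margin of ligand: 10.3%

Exchanged complex not read as complex with one exchanged: 48.9%

The unread part exceeds the margin, so one further ligand on each unread complex would overdraw the account, and part of it must have formed without ligand. Further exchange draws on the margin. The line to carry is the keep, the fraction of exchanged complex that stands as complex with one exchanged:

keep = 0.421

My own reckoning holds the keep and the booked amount steady to 8.0 d, which gives 35.6%.

The forecast gave 35.2%, chose amber, and put amber at 53% and violet at 40%. Of the stall it said: “This suggests reversible steps”.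

The flask gives 34.8% at 8.0 d, with amber the best choice, 52.0% after amber and 34.6% after violet, so the forecast's violet stands 5.4 points too high. Free incoming ligand is down to 0.0114% of its charge at 8.00 d.

    complex with one exchanged + incoming ligand → leaving ligand + complex with two exchanged (k = 0.0862 L mol⁻¹ h⁻¹, Ea = 83.0 kJ mol⁻¹)
    complex with one exchanged ⇌ isomer of the product (K = 1.20, k = 0.0664 h⁻¹, Ea = 95.0 kJ mol⁻¹, ΔH = −24.0 kJ mol⁻¹)
    starting complex + incoming ligand → leaving ligand + complex with one exchanged (k = 0.688 L mol⁻¹ h⁻¹, Ea = 77.0 kJ mol⁻¹)
    complex with two exchanged + incoming ligand → leaving ligand + complex with three exchanged (k = 0.470 L mol⁻¹ h⁻¹, Ea = 76.0 kJ mol⁻¹)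
    2 starting complex → self-condensation product (k = 2.18 × 10⁻⁴ L mol⁻¹ h⁻¹, Ea = 111 kJ mol⁻¹)
    complex with three exchanged + incoming ligand → leaving ligand + complex with four exchanged (k = 0.0399 L mol⁻¹ h⁻¹, Ea = 73.0 kJ mol⁻¹)
    (constants at 50 °C)

By the ledger, amber leaves 53.1% of exchanged complex in the flask. The keep turns that into 22.4%, and with the part taken out the reckoning reaches 53.7%, against 52.0% computed.

The flask with 0.095 M of incoming ligand has 38.0% of ligand per starting complex charged; with that ligand booked to first exchange, the keep gives 16.0%. The computed result is 16.5%.

The runs are simulated for an exercise, noise included.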